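**Retrosynthetic overview**
1. The glyceride C–O bond is made last, by opening (S)-glycidyl acetate with the diketo acid at the epoxide CH2. The chain ketone comes from an acyl chloride/alkylzinc coupling of a ring keto acid with a six-carbon iodo ester made from (R)-3-methylglutaric acid monomethyl ester.
2. Enabling feature: the quaternary ring carbon is α to the ring-bound ketone C=O, the neighbouring ring CH carries the 3-oxobutyl chain cis to that C=O, and the first CH2 of this chain is β to the methyl ketone C=O. An oxygen bridge from the C=O carbon to that CH2 hides both in a cis-fused γ-lactone (temporary five-membered ring): an α-methylbutenolide before annulation, a β-acyloxy ketone after Wacker oxidation.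
3. Key disconnection: formal [4+2] of (5R)-5-allyl-3-methylbutenolide with 3-silyloxy-4-methylpenta-1,3-diene. The Me2C–CH bond forms first, then the ring closes by the bond from the ring CH2 to the quaternary carbon. The one bought stereocentre (from (R)-epichlorohydrin) sets both ring stereocentres and is erased in the E1cB lactone opening.
4. Ring order: butenolide (temporary) first, six-membered carbocycle second (key step), then deoxygenation, lactone opening and hydrogenation.

Key step: step 7

Remark: compounds 8–10 (sulfur-bearing carbon; also sulfur in 10) and F2 (lactone α-carbon) are handled as epimer mixtures. These centres carry no descriptor and are destroyed or fixed in the following step.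

**Route**

Step 1
Reactants: 1 4-methylpent-1-en-3-ol
Product: 2 4-methylpent-1-en-3-one
Conditions: IBX (1.5 equiv), EtOAc, 75 °C; filter, distil
Reagents that add atoms: none
Why: IBX oxidation of a secondary allylic alcohol to the vinyl ketone under neutral conditions that do not add to the enone.

Step 2
Reactants: 2 4-methylpent-1-en-3-one
Product: 3 tert-butyl(dimethyl)[(4-methylpenta-1,3-dien-3-yl)oxy]silane
Conditions: tBuMe2SiOSO2CF3 (1.1 equiv), Et3N (1.5 equiv), CH2Cl2, 0 °C
Reagents that add atoms: tert-butyldimethylsilyl trifluoromethanesulfonate, CC(C)(C)[Si](C)(C)OS(=O)(=O)C(F)(F)F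
Why: Soft enolisation and O-silylation of the vinyl ketone at its only α-CH should give the 2-silyloxy diene, as in the standard preparation of 2-silyloxybutadienes.

Step 3
Reactants: 4 (2R)-2-(chloromethyl)oxirane
Product: 5 (2R)-1-chloropent-4-en-2-ol
Conditions: CH2=CHMgBr (1.2 equiv), CuI (10 mol %), THF, −40 to −20 °C; dilute HCl quench
Reagents that add atoms: vinylmagnesium bromide, C=C[Mg]Br
Why: Copper-catalysed Grignard opening of the epoxide at its unsubstituted carbon; the stereocentre is not touched.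

Step 4
Reactants: 5 (2R)-1-chloropent-4-en-2-ol
Product: 6 (2R)-2-(prop-2-en-1-yl)oxirane
Conditions: powdered NaOH, Et2O, rt; distil
Reagents that add atoms: none
Why: Intramolecular Williamson closure of the chlorohydrin to the epoxide with retention at the carbinol carbon.

Step 5
Reactants: 6 (2R)-2-(prop-2-en-1-yl)oxirane; 7 2-(phenylsulfanyl)propanoic acid
Product: 9 (5R)-3-methyl-3-(phenylsulfanyl)-5-(prop-2-en-1-yl)oxolan-2-one, via hydroxy acid 8 (not isolated)
Conditions: 7, LiN(iPr)2 (2.1 equiv), THF, 0 °C; then 6, 0 °C to rt; 1 M HCl; then TsOH·H2O (5 mol %), toluene, 60 °C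
Reagents that add atoms: none
Why: The dianion of the α-phenylthio acid opens the terminal epoxide at CH2 and acid closes the γ-lactone (sulfenylated lactone synthesis); the carbinol centre is retained.

Step 6
Reactants: 9 (5R)-3-methyl-3-(phenylsulfanyl)-5-(prop-2-en-1-yl)oxolan-2-one
Product: 11 (5R)-3-methyl-5-(prop-2-en-1-yl)furan-2(5H)-one, via sulfoxide 10 (not isolated)
Conditions: mCPBA (1.0 equiv), CH2Cl2, −20 °C; NaHCO3 wash; then toluene, 110 °C
Reagents that add atoms: none
Why: Sulfide oxidation followed by thermal syn-elimination of the sulfoxide (dehydrosulfenylation) should place the double bond in the ring as the conjugated trisubstituted butenolide; the neutral conditions keep the γ-stereocentre.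

Step 7
Reactants: 3 tert-butyl(dimethyl)[(4-methylpenta-1,3-dien-3-yl)oxy]silane; 11 (5R)-3-methyl-5-(prop-2-en-1-yl)furan-2(5H)-one
Product: 12 (3R,3aS,7aR)-5-{[tert-butyl(dimethyl)silyl]oxy}-4,4,7a-trimethyl-3-(prop-2-en-1-yl)-3a,4,7,7a-tetrahydro-2-benzofuran-1(3H)-one
Conditions: 3 (2 equiv), HN(SO2CF3)2 (10 mol %), CH2Cl2, −78 to −30 °C; Et3N quench
Reagents that add atoms: none
Why: HN(SO2CF3)2 protodesilylates a trace of 3 to the silyl triflimide, which silylates the lactone carbonyl of 11; the Me2C= carbon of 3 then adds to the β-carbon of 11 (Mukaiyama–Michael), and the resulting silyl ketene acetal attacks the terminal CH2 of the silyl-activated vinyl ketone unmasked from the diene, closing the six-membered ring by the bond between the ring CH2 and the quaternary carbon (6-endo-trig Michael closure, net [4+2]) and leaving the silyl enol ether. The closest known reaction type is the triflimide- or Lewis-acid-catalysed stepwise Diels–Alder (double Michael) reaction of hindered 2-silyloxy dienes with α-substituted cyclic enones and unsaturated lactones. The CH stereocentre is controlled by the bought γ-stereocentre of 11, because the bulky tertiary carbon enters anti to the allyl group. The quaternary stereocentre is controlled by the tether, because the three-carbon arm on that face can only reach the same face of the planar ketene acetal, so the new ring is cis-fused. The step needs regioselectivity, secured by the silyloxy group on the carbon next to the Me2C= terminus, and π-facial selectivity, secured by the γ-allyl group that is erased later; the stepwise path avoids the s-cis penalty that the inside methyl group of the diene would impose on a concerted cycloaddition.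

Step 8
Reactants: 12 (3R,3aS,7aR)-5-{[tert-butyl(dimethyl)silyl]oxy}-4,4,7a-trimethyl-3-(prop-2-en-1-yl)-3a,4,7,7a-tetrahydro-2-benzofuran-1(3H)-one
Product: 13 (3R,3aS,7aR)-4,4,7a-trimethyl-1-oxo-3-(prop-2-en-1-yl)-1,3,3a,4,7,7a-hexahydro-2-benzofuran-5-yl trifluoromethanesulfonate
Conditions: CsF (3 equiv), PhN(SO2CF3)2 (1.5 equiv), DME, rt
Reagents that add atoms: N-phenylbis(trifluoromethanesulfonimide), O=S(=O)(N(c1ccccc1)S(=O)(=O)C(F)(F)F)C(F)(F)F
Why: Fluoride cleaves the silyl enol ether to the caesium enolate, which is O-triflated (direct silyl enol ether to enol triflate conversion); the double bond position is fixed by the quaternary neighbour.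

Step 9
Reactants: 13 (3R,3aS,7aR)-4,4,7a-trimethyl-1-oxo-3-(prop-2-en-1-yl)-1,3,3a,4,7,7a-hexahydro-2-benzofuran-5-yl trifluoromethanesulfonate
Product: 14 (3R,3aS,7aR)-4,4,7a-trimethyl-3-(prop-2-en-1-yl)-3a,4,7,7a-tetrahydro-2-benzofuran-1(3H)-one
Conditions: Pd(PPh3)4 (5 mol %), LiCl (3 equiv), Bu3SnH (1.5 equiv), THF, 60 °C
Reagents that add atoms: none
Why: Palladium-catalysed reduction of the enol triflate with tributyltin hydride (Stille-type hydride transfer) removes the oxygen that steered the annulation.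

Step 10
Reactants: 14 (3R,3aS,7aR)-4,4,7a-trimethyl-3-(prop-2-en-1-yl)-3a,4,7,7a-tetrahydro-2-benzofuran-1(3H)-one
Product: 15 (3R,3aS,7aR)-4,4,7a-trimethyl-3-(2-oxopropyl)-3a,4,7,7a-tetrahydro-2-benzofuran-1(3H)-one
Conditions: PdCl2 (10 mol %), Cu(OAc)2 (20 mol %), O2 (1 atm), N,N-dimethylacetamide/H2O 7:1, rt
Reagents that add atoms: water, O
Why: Tsuji–Wacker oxidation of the terminal alkene to the methyl ketone; the hindered disubstituted ring alkene should not react.

Step 11
Reactants: 15 (3R,3aS,7aR)-4,4,7a-trimethyl-3-(2-oxopropyl)-3a,4,7,7a-tetrahydro-2-benzofuran-1(3H)-one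
Product: 17 (1R,2S)-1,3,3-trimethyl-2-(3-oxobutyl)cyclohexane-1-carboxylic acid, via enone carboxylate salt 16 (not isolated)
Conditions: DBU (1.5 equiv), THF, 0 °C to rt; then 10% Pd/C, H2 (1 atm), MeOH; 1 M HCl work-up
Reagents that add atoms: none
Why: E1cB elimination of the β-acyloxy ketone expels the lactone carboxylate, and the enone and ring alkene are hydrogenated over palladium on carbon before the carboxylate can add back; the erased carbinol centre leaves the two ring stereocentres untouched.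

Step 12
Reactants: 18 (3R)-5-methoxy-3-methyl-5-oxopentanoic acid
Product: 19 methyl (3R)-5-hydroxy-3-methylpentanoate
Conditions: BH3·SMe2 (1.1 equiv), THF, −10 °C to rt; aqueous work-up; used at once
Reagents that add atoms: none
Why: Chemoselective borane reduction of the carboxylic acid in the presence of the methyl ester.

Step 13
Reactants: 19 methyl (3R)-5-hydroxy-3-methylpentanoate
Product: 20 methyl (3S)-5-iodo-3-methylpentanoate
Conditions: I2 (1.2 equiv), PPh3 (1.2 equiv), imidazole (1.5 equiv), CH2Cl2, 0 °C to rt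
Reagents that add atoms: iodine, II
Why: Appel-type iodination of the primary alcohol; the descriptor changes only because iodine raises the priority of that branch.

Step 14
Reactants: 17 (1R,2S)-1,3,3-trimethyl-2-(3-oxobutyl)cyclohexane-1-carboxylic acid; 20 methyl (3S)-5-iodo-3-methylpentanoate
Product: 23 methyl (3R)-3-methyl-6-oxo-6-[(1R,2S)-1,3,3-trimethyl-2-(3-oxobutyl)cyclohexyl]hexanoate, via acid chloride 21 (not isolated), via alkylzinc iodide 22 (not isolated)
Conditions: 17, (COCl)2 (1.5 equiv), DMF (cat.), CH2Cl2, 0 °C to rt, evaporate; 20, Zn dust (activated with BrCH2CH2Br and Me3SiCl), THF, 40 °C; then both, Pd(PPh3)4 (5 mol %), THF, 0 °C to rt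
Reagents that add atoms: none
Why: Negishi acylation: zinc insertion gives an ester-tolerant alkylzinc iodide that couples with the acid chloride under palladium catalysis without touching the methyl ketone.

Step 15
Reactants: 23 methyl (3R)-3-methyl-6-oxo-6-[(1R,2S)-1,3,3-trimethyl-2-(3-oxobutyl)cyclohexyl]hexanoate
Product: 24 (3R)-3-methyl-6-oxo-6-[(1R,2S)-1,3,3-trimethyl-2-(3-oxobutyl)cyclohexyl]hexanoic acid
Conditions: LiOH·H2O (2 equiv), THF/H2O 3:1, 0 °C to rt; 1 M HCl
Reagents that add atoms: lithium hydroxide, [Li+].[OH-]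
Why: Saponification of the unhindered methyl ester; no stereocentre is α to a carbonyl with a hydrogen, so none can epimerise.

Step 16
Reactants: 25 (2R)-oxiran-2-ylmethanol
Product: 26 (2S)-oxiran-2-ylmethyl acetate
Conditions: Ac2O (1.2 equiv), Et3N (1.5 equiv), DMAP (2 mol %), CH2Cl2, 0 °C
Reagents that add atoms: acetic anhydride, CC(=O)OC(C)=O
Why: DMAP-catalysed acetylation of the primary alcohol; the stereocentre is untouched and the descriptor changes only by priority.

Step 17
Reactants: 24 (3R)-3-methyl-6-oxo-6-[(1R,2S)-1,3,3-trimethyl-2-(3-oxobutyl)cyclohexyl]hexanoic acid; 26 (2S)-oxiran-2-ylmethyl acetate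
Product: 27 (2R)-3-(acetyloxy)-2-hydroxypropyl (3R)-3-methyl-6-oxo-6-[(1R,2S)-1,3,3-trimethyl-2-(3-oxobutyl)cyclohexyl]hexanoate
Conditions: 26 (1.5 equiv), trans-N,N'-bis(3,5-di-tert-butylsalicylidene)-1,2-cyclohexanediaminocobalt (divalent cobalt, 2 mol %, oxidised by air with 24 to the active trivalent cobalt carboxylate; the complex is taken as the enantiomer that a test run shows to be the matched one), iPr2NEt (1 equiv), tert-butyl methyl ether, rt
Reagents that add atoms: none
Why: Cobalt–salen-catalysed opening of a terminal epoxide by a carboxylic acid at the CH2 terminus should give the 1-acyl-3-acetyl glycerol with the free secondary hydroxyl directly; the stereocentre of 26 becomes the carbinol centre unchanged.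

**Compound list**
1 | 4-methylpent-1-en-3-ol (racemic) | C=CC(O)C(C)C | starting material
2 | 4-methylpent-1-en-3-one | C=CC(=O)C(C)C | intermediate
3 | tert-butyl(dimethyl)[(4-methylpenta-1,3-dien-3-yl)oxy]silane | C=CC(O[Si](C)(C)C(C)(C)C)=C(C)C | intermediate
4 | (2R)-2-(chloromethyl)oxirane | ClC[C@H]1CO1 | starting material
5 | (2R)-1-chloropent-4-en-2-ol | ClC[C@H](O)CC=C | intermediate
6 | (2R)-2-(prop-2-en-1-yl)oxirane | C=CC[C@@H]1CO1 | intermediate
7 | 2-(phenylsulfanyl)propanoic acid (racemic) | CC(Sc1ccccc1)C(=O)O | starting material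
8 | (4R)-4-hydroxy-2-methyl-2-(phenylsulfanyl)hept-6-enoic acid | C=CC[C@@H](O)CC(C)(Sc1ccccc1)C(=O)O | intermediate (not isolated)
9 | (5R)-3-methyl-3-(phenylsulfanyl)-5-(prop-2-en-1-yl)oxolan-2-one | C=CC[C@@H]1CC(C)(Sc2ccccc2)C(=O)O1 | intermediate
10 | (5R)-3-methyl-3-(phenylsulfinyl)-5-(prop-2-en-1-yl)oxolan-2-one | C=CC[C@@H]1CC(C)(S(=O)c2ccccc2)C(=O)O1 | intermediate (not isolated)
11 | (5R)-3-methyl-5-(prop-2-en-1-yl)furan-2(5H)-one | C=CC[C@H]1OC(=O)C(C)=C1 | intermediate
12 | (3R,3aS,7aR)-5-{[tert-butyl(dimethyl)silyl]oxy}-4,4,7a-trimethyl-3-(prop-2-en-1-yl)-3a,4,7,7a-tetrahydro-2-benzofuran-1(3H)-one | C=CC[C@H]1OC(=O)[C@]2(C)CC=C(O[Si](C)(C)C(C)(C)C)C(C)(C)[C@H]12 | intermediate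
13 | (3R,3aS,7aR)-4,4,7a-trimethyl-1-oxo-3-(prop-2-en-1-yl)-1,3,3a,4,7,7a-hexahydro-2-benzofuran-5-yl trifluoromethanesulfonate | C=CC[C@H]1OC(=O)[C@]2(C)CC=C(OS(=O)(=O)C(F)(F)F)C(C)(C)[C@H]12 | intermediate
14 | (3R,3aS,7aR)-4,4,7a-trimethyl-3-(prop-2-en-1-yl)-3a,4,7,7a-tetrahydro-2-benzofuran-1(3H)-one | C=CC[C@H]1OC(=O)[C@]2(C)CC=CC(C)(C)[C@H]12 | intermediate
15 | (3R,3aS,7aR)-4,4,7a-trimethyl-3-(2-oxopropyl)-3a,4,7,7a-tetrahydro-2-benzofuran-1(3H)-one | CC(=O)C[C@H]1OC(=O)[C@]2(C)CC=CC(C)(C)[C@H]12 | intermediate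
16 | 1,8-diazabicyclo[5.4.0]undec-7-enium (1R,6S)-1,5,5-trimethyl-6-[(1E)-3-oxobut-1-en-1-yl]cyclohex-3-ene-1-carboxylate | CC(=O)/C=C/[C@H]1C(C)(C)C=CC[C@@]1(C)C(=O)[O-].C1CCC2=[NH+]CCCN2CC1 | intermediate (not isolated)
17 | (1R,2S)-1,3,3-trimethyl-2-(3-oxobutyl)cyclohexane-1-carboxylic acid | CC(=O)CC[C@H]1C(C)(C)CCC[C@@]1(C)C(=O)O | intermediate
18 | (3R)-5-methoxy-3-methyl-5-oxopentanoic acid | OC(=O)C[C@@H](C)CC(=O)OC | starting material
19 | methyl (3R)-5-hydroxy-3-methylpentanoate | OCC[C@@H](C)CC(=O)OC | intermediate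
20 | methyl (3S)-5-iodo-3-methylpentanoate | ICC[C@@H](C)CC(=O)OC | intermediate
21 | (1R,2S)-1,3,3-trimethyl-2-(3-oxobutyl)cyclohexane-1-carbonyl chloride | CC(=O)CC[C@H]1C(C)(C)CCC[C@@]1(C)C(Cl)=O | intermediate (not isolated)
22 | iodo[(3S)-5-methoxy-3-methyl-5-oxopentyl]zinc | I[Zn]CC[C@@H](C)CC(=O)OC | intermediate (not isolated)
23 | methyl (3R)-3-methyl-6-oxo-6-[(1R,2S)-1,3,3-trimethyl-2-(3-oxobutyl)cyclohexyl]hexanoate | CC(=O)CC[C@H]1C(C)(C)CCC[C@@]1(C)C(=O)CC[C@@H](C)CC(=O)OC | intermediate
24 | (3R)-3-methyl-6-oxo-6-[(1R,2S)-1,3,3-trimethyl-2-(3-oxobutyl)cyclohexyl]hexanoic acid | CC(=O)CC[C@H]1C(C)(C)CCC[C@@]1(C)C(=O)CC[C@@H](C)CC(=O)O | intermediate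
25 | (2R)-oxiran-2-ylmethanol | OC[C@@H]1CO1 | starting material
26 | (2S)-oxiran-2-ylmethyl acetate | CC(=O)OC[C@@H]1CO1 | intermediate
27 | (2R)-3-(acetyloxy)-2-hydroxypropyl (3R)-3-methyl-6-oxo-6-[(1R,2S)-1,3,3-trimethyl-2-(3-oxobutyl)cyclohexyl]hexanoate | CC(=O)CC[C@H]1C(C)(C)CCC[C@@]1(C)C(=O)CC[C@@H](C)CC(=O)OC[C@H](O)COC(C)=O | target

**Step count and risks**
Total steps: 17. Longest linear sequence: 12 steps (steps 3–11, 14, 15, 17).

Steps most likely to fail:

1. Step 7. Two crowded carbons must join in the first bond-forming event, so the annulation may be too slow and the diene may be lost to protodesilylation or oligomerisation, or the sequence may stop after the first Michael addition without ring closure.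
Fallback, setting out from 11 and returning at 17: commercial 5-bromo-2,2-dimethylpentanoic acid is esterified with N-hydroxyphthalimide (DIC, DMAP cat.) to 1,3-dioxoisoindolin-2-yl 5-bromo-2,2-dimethylpentanoate F1. Photoredox decarboxylation (Ru(bpy)3(PF6)2 cat., Hantzsch ester, iPr2NEt, CH2Cl2, blue light) should give the tertiary radical, which adds to the β-carbon of 11 anti to the allyl group (Giese addition) to give (4R,5R)-4-(5-bromo-2-methylpentan-2-yl)-3-methyl-5-(prop-2-en-1-yl)oxolan-2-one F2. LiN(SiMe3)2 in THF/DMPU (−78 to 0 °C) forms the lactone enolate, whose 6-exo-tet alkylation makes the bond between the ring CH2 and the quaternary carbon and should give cis-fused (3R,3aS,7aR)-4,4,7a-trimethyl-3-(prop-2-en-1-yl)hexahydro-2-benzofuran-1(3H)-one F3. Wacker oxidation as in step 10 gives (3R,3aS,7aR)-4,4,7a-trimethyl-3-(2-oxopropyl)hexahydro-2-benzofuran-1(3H)-one F4. DBU then opens the lactone to (1R,2S)-1,3,3-trimethyl-2-[(1E)-3-oxobut-1-en-1-yl]cyclohexane-1-carboxylic acid F5 (as its salt), which is hydrogenated as in step 11 to 17.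

2. Step 14. Oxidative addition and transmetalation at the neopentyl-type acyl chloride may be slow, so decarbonylation of the acylpalladium species or homocoupling of the zinc reagent may take over.
Fallback, setting out from 20 and 17 and returning at 24: ester 20 is reduced with iBu2AlH (CH2Cl2, −78 to 0 °C) to (3S)-5-iodo-3-methylpentan-1-ol F6, which is silylated (tBuMe2SiCl, imidazole) to tert-butyl{[(3S)-5-iodo-3-methylpentyl]oxy}dimethylsilane F7. Iodine–lithium exchange (tBuLi, 2 equiv, Et2O, −78 °C) gives [(3R)-5-{[tert-butyl(dimethyl)silyl]oxy}-3-methylpentyl]lithium F8. Acid 17 is treated with LiN(iPr)2 (2.2 equiv, THF, −78 °C), which forms the lithium carboxylate and masks the methyl ketone as its enolate. F8 (3 equiv) is then added and the mixture warmed to 0 °C (ketone synthesis from a lithium carboxylate and an alkyllithium); aqueous work-up should give (4R)-6-{[tert-butyl(dimethyl)silyl]oxy}-4-methyl-1-[(1R,2S)-1,3,3-trimethyl-2-(3-oxobutyl)cyclohexyl]hexan-1-one F9. HF·pyridine frees (4R)-6-hydroxy-4-methyl-1-[(1R,2S)-1,3,3-trimethyl-2-(3-oxobutyl)cyclohexyl]hexan-1-one F10, and Jones oxidation (CrO3, H2SO4, acetone, 0 °C) gives acid 24.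

3. Step 17. Attack at the internal epoxide carbon, or acyl migration between the glycerol oxygens during the reaction, may erode the regiochemical purity of the diacylglycerol.
Fallback, setting out from 24 and returning at 27: Steglich esterification of 24 with commercial (S)-(2,2-dimethyl-1,3-dioxolan-4-yl)methanol (DCC, DMAP cat., CH2Cl2) gives [(4R)-2,2-dimethyl-1,3-dioxolan-4-yl]methyl (3R)-3-methyl-6-oxo-6-[(1R,2S)-1,3,3-trimethyl-2-(3-oxobutyl)cyclohexyl]hexanoate F11. The acetonide is removed with aqueous acetic acid (40 °C) to give (2R)-2,3-dihydroxypropyl (3R)-3-methyl-6-oxo-6-[(1R,2S)-1,3,3-trimethyl-2-(3-oxobutyl)cyclohexyl]hexanoate F12. Acetyl chloride (1.05 equiv) with 2,4,6-collidine in CH2Cl2 at −78 °C should acetylate the primary hydroxyl selectively to give 27.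

**Further compounds**
F1 | step 7 | 1,3-dioxoisoindolin-2-yl 5-bromo-2,2-dimethylpentanoate | BrCCCC(C)(C)C(=O)ON1C(=O)c2ccccc2C1=O
F2 | step 7 | (4R,5R)-4-(5-bromo-2-methylpentan-2-yl)-3-methyl-5-(prop-2-en-1-yl)oxolan-2-one | C=CC[C@H]1OC(=O)C(C)[C@@H]1C(C)(C)CCCBr
F3 | step 7 | (3R,3aS,7aR)-4,4,7a-trimethyl-3-(prop-2-en-1-yl)hexahydro-2-benzofuran-1(3H)-one | C=CC[C@H]1OC(=O)[C@]2(C)CCCC(C)(C)[C@H]12
F4 | step 7 | (3R,3aS,7aR)-4,4,7a-trimethyl-3-(2-oxopropyl)hexahydro-2-benzofuran-1(3H)-one | CC(=O)C[C@H]1OC(=O)[C@]2(C)CCCC(C)(C)[C@H]12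
F5 | step 7 | (1R,2S)-1,3,3-trimethyl-2-[(1E)-3-oxobut-1-en-1-yl]cyclohexane-1-carboxylic acid | CC(=O)/C=C/[C@H]1C(C)(C)CCC[C@@]1(C)C(=O)O
F6 | step 14 | (3S)-5-iodo-3-methylpentan-1-ol | ICC[C@@H](C)CCO
F7 | step 14 | tert-butyl{[(3S)-5-iodo-3-methylpentyl]oxy}dimethylsilane | ICC[C@@H](C)CCO[Si](C)(C)C(C)(C)C
F8 | step 14 | [(3R)-5-{[tert-butyl(dimethyl)silyl]oxy}-3-methylpentyl]lithium | [Li]CC[C@@H](C)CCO[Si](C)(C)C(C)(C)C
F9 | step 14 | (4R)-6-{[tert-butyl(dimethyl)silyl]oxy}-4-methyl-1-[(1R,2S)-1,3,3-trimethyl-2-(3-oxobutyl)cyclohexyl]hexan-1-one | CC(=O)CC[C@H]1C(C)(C)CCC[C@@]1(C)C(=O)CC[C@@H](C)CCO[Si](C)(C)C(C)(C)C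
F10 | step 14 | (4R)-6-hydroxy-4-methyl-1-[(1R,2S)-1,3,3-trimethyl-2-(3-oxobutyl)cyclohexyl]hexan-1-one | CC(=O)CC[C@H]1C(C)(C)CCC[C@@]1(C)C(=O)CC[C@@H](C)CCO
F11 | step 17 | [(4R)-2,2-dimethyl-1,3-dioxolan-4-yl]methyl (3R)-3-methyl-6-oxo-6-[(1R,2S)-1,3,3-trimethyl-2-(3-oxobutyl)cyclohexyl]hexanoate | CC(=O)CC[C@H]1C(C)(C)CCC[C@@]1(C)C(=O)CC[C@@H](C)CC(=O)OC[C@H]2COC(C)(C)O2
F12 | step 17 | (2R)-2,3-dihydroxypropyl (3R)-3-methyl-6-oxo-6-[(1R,2S)-1,3,3-trimethyl-2-(3-oxobutyl)cyclohexyl]hexanoate | CC(=O)CC[C@H]1C(C)(C)CCC[C@@]1(C)C(=O)CC[C@@H](C)CC(=O)OC[C@H](O)CO
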